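The tetrahydrofuran (O1; C2 with ring A; C3 with C9H2OH; C4 with carbinol Ca and ring B; C5H2) is cut at O1–C5. O1–C2–C3 is the enol of a ring A aroyl ester and C5 is the only unsubstituted ring carbon, so the ring maps onto a 1-aroylcyclopropane-1-carboxylate (C3, C4, C5). A single iodide-catalysed Cloke–Wilson ring expansion cleaves C3–C5, joins the ketone oxygen to C5 and leaves Ca and C4 untouched. The precursor is a methyl 1-aroyl-2-(α-silyloxybenzyl)cyclopropane-1-carboxylate; its Ca/C4 pair is fixed beforehand by a Shi epoxidation and an invertive 3-exo epoxide opening.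

Key step: step 8

Remark: the benzyl ethers of vanillin and of vanillic acid are taken as purchased starting materials; both aryl benzyl ethers are shed in the same hydrogenation that saturates C2=C3.
Remark: Ca and C4 are set by reagent control and a stereospecific inversion instead of acyclic 1,2-induction from an α-silyloxy aldehyde, because such an aldehyde racemises easily and a methylene donor is expected to add anti to its C–O bond, which leads to the Ca/C4 epimer; C3 of the cyclopropane may have either configuration.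

Step 1
Reactants: 1 4-(benzyloxy)-3-methoxybenzaldehyde; 2 vinylmagnesium bromide
Product: 3 rac-1-[4-(benzyloxy)-3-methoxyphenyl]prop-2-en-1-ol
Conditions: CH2=CHMgBr (1.2 equiv), THF, 0 °C; aq NH4Cl
Reagents that add atoms: none
Why: Grignard 1,2-addition of the vinyl group to a non-enolisable aldehyde gives the racemic allylic alcohol, whose stereocentre is erased in the next step.

Step 2
Reactants: 3 rac-1-[4-(benzyloxy)-3-methoxyphenyl]prop-2-en-1-ol; 4 trimethyl orthoacetate
Product: 6 methyl (E)-5-[4-(benzyloxy)-3-methoxyphenyl]pent-4-enoate, via mixed ketene acetal 5 (not isolated)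
Conditions: MeC(OMe)3 (6 equiv), EtCO2H (5 mol %), 110–130 °C, MeOH distilled off
Reagents that add atoms: none
Why: Johnson–Claisen rearrangement, in which acid-catalysed exchange with the orthoester gives ketene acetal 5 and its chair [3,3] shift with the aryl group equatorial forms the C3–C5 bond and the conjugated (E)-styrenyl alkene.

Step 3
Reactants: 6 methyl (E)-5-[4-(benzyloxy)-3-methoxyphenyl]pent-4-enoate
Product: 7 methyl 3-[(2R,3R)-3-[4-(benzyloxy)-3-methoxyphenyl]oxiran-2-yl]propanoate
Conditions: D-fructose-derived Shi ketone (30 mol %), KHSO5 (Oxone), K2CO3, Bu4NHSO4, MeCN–CH2(OMe)2/aq Na2B4O7 buffer (pH 10.5), 0 °C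
Reagents that add atoms: potassium peroxymonosulfate (KHSO5), [K+].[O-]S(=O)(=O)OO
Why: Shi asymmetric epoxidation, in which the dioxirane of the D-fructose-derived ketone transfers oxygen to the trans-β-alkylstyrene through the spiro transition state known to deliver (R,R)-epoxides from this alkene class, so that Ca (R) and C4 (R) are set by reagent control, while the basic buffer protects the acid-labile electron-rich aryl epoxide, which is carried on without chromatography.

Step 4
Reactants: 7 methyl 3-[(2R,3R)-3-[4-(benzyloxy)-3-methoxyphenyl]oxiran-2-yl]propanoate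
Product: 8 methyl (1R,2R)-2-[(S)-[4-(benzyloxy)-3-methoxyphenyl](hydroxy)methyl]cyclopropane-1-carboxylate
Conditions: KN(SiMe3)2 (1.2 equiv), 18-crown-6, THF, −78 → 0 °C; aq NH4Cl
Reagents that add atoms: none
Why: Intramolecular 3-exo-tet alkylation of the ester enolate by the epoxide (attack at the benzylic carbon would be a disfavoured 4-endo opening) forms C3–C4 with inversion at C4 and retention at Ca, which fixes the Ca (S)/C4 pair of the target, and the crown-complexed potassium enolate should close through the open transition state that puts the ester trans to the carbinol arm, where the alkoxide cannot lactonise.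

Step 5
Reactants: 8 methyl (1R,2R)-2-[(S)-[4-(benzyloxy)-3-methoxyphenyl](hydroxy)methyl]cyclopropane-1-carboxylate
Product: 9 methyl (1R,2R)-2-[(S)-[4-(benzyloxy)-3-methoxyphenyl][(tert-butyldimethylsilyl)oxy]methyl]cyclopropane-1-carboxylate
Conditions: TBSCl, imidazole, DMF, rt
Reagents that add atoms: tert-butyldimethylsilyl chloride, CC(C)(C)[Si](C)(C)Cl
Why: Standard silylation of the secondary benzylic alcohol gives a base-stable ether that blocks lactonisation onto the C3 carboxyl in all later steps and touches no stereocentre.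

Step 6
Reactants: 10 4-(benzyloxy)-3-methoxybenzoic acid
Product: 11 4-(benzyloxy)-3-methoxybenzoyl chloride
Conditions: (COCl)2, DMF (cat.), CH2Cl2, 0 °C → rt
Reagents that add atoms: oxalyl chloride, O=C(Cl)C(=O)Cl
Why: Vilsmeier-type activation of the carboxylic acid gives the aroyl chloride, which is used crude.

Step 7
Reactants: 9 methyl (1R,2R)-2-[(S)-[4-(benzyloxy)-3-methoxyphenyl][(tert-butyldimethylsilyl)oxy]methyl]cyclopropane-1-carboxylate; 11 4-(benzyloxy)-3-methoxybenzoyl chloride
Product: 12 methyl (2R)-1-[4-(benzyloxy)-3-methoxybenzoyl]-2-[(S)-[4-(benzyloxy)-3-methoxyphenyl][(tert-butyldimethylsilyl)oxy]methyl]cyclopropane-1-carboxylate (either configuration at C1 of the cyclopropane, which is C3 of the target)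
Conditions: LiN(i-Pr)2 (1.2 equiv), THF, −78 °C; then 11, −78 → −30 °C
Reagents that add atoms: none
Why: Deprotonation of a methyl cyclopropanecarboxylate at low temperature and C-acylation of the lithium enolate by an aroyl chloride (crossed Claisen-type acylation) creates the quaternary C3 without touching Ca and C4, and the configuration at C3, expected with the aroyl group trans to the arm, is irrelevant.

Step 8
Reactants: 12 methyl (2R)-1-[4-(benzyloxy)-3-methoxybenzoyl]-2-[(S)-[4-(benzyloxy)-3-methoxyphenyl][(tert-butyldimethylsilyl)oxy]methyl]cyclopropane-1-carboxylate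
Product: 14 methyl (4S)-2-[4-(benzyloxy)-3-methoxyphenyl]-4-[(S)-[4-(benzyloxy)-3-methoxyphenyl][(tert-butyldimethylsilyl)oxy]methyl]-4,5-dihydrofuran-3-carboxylate, via iodomagnesium enolate 13 (not isolated)
Conditions: MgI2 (20 mol %), THF, 60 °C
Reagents that add atoms: none
Why: Magnesium iodide chelates the two carbonyl groups on C3 and iodide attacks the unsubstituted ring carbon C5 in an SN2 homoconjugate opening that cleaves C3–C5 and releases the ring strain as the chelated enolate 13. The aryl ketone oxygen of 13 then displaces iodide from C5 in a 5-exo-tet O-alkylation, which forms O1–C5, closes the 4,5-dihydrofuran and returns the catalyst; closure at carbon only regenerates the cyclopropane, so both C3 epimers of 12 drain into one product. This is the nucleophile-catalysed form of the Cloke–Wilson rearrangement, a known reaction type for 1-acylcyclopropane-1-carboxylates. No stereocentre is created, because C3 becomes trigonal and Ca and C4 keep all their bonds. The step needs opening at C5 and not at C4, which is secured by C5 being primary while C4 is secondary, shielded by the branched silyloxybenzyl arm and inductively deactivated by the β-oxygen; closure through the ketone oxygen and not the ester oxygen is favoured because it gives the aryl-conjugated vinylogous carbonate.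

Step 9
Reactants: 14 methyl (4S)-2-[4-(benzyloxy)-3-methoxyphenyl]-4-[(S)-[4-(benzyloxy)-3-methoxyphenyl][(tert-butyldimethylsilyl)oxy]methyl]-4,5-dihydrofuran-3-carboxylate
Product: 16 methyl (2S,3R,4S)-4-[(S)-[(tert-butyldimethylsilyl)oxy](4-hydroxy-3-methoxyphenyl)methyl]-2-(4-hydroxy-3-methoxyphenyl)tetrahydrofuran-3-carboxylate (2,3-cis, 3,4-cis), via bisphenol dihydrofuran 15 (not isolated)
Conditions: H2 (3 atm), 10% Pd/C, EtOAc–MeOH, rt
Reagents that add atoms: none
Why: Palladium-catalysed hydrogenolysis removes both aryl benzyl ethers (15) and heterogeneous syn hydrogenation of the tetrasubstituted enol ether should occur from the face opposite the bulky C4 arm, which sets C2 (S) with ring A cis to that arm and leaves C3 cis (3R) for correction in the next step.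

Step 10
Reactants: 16 methyl (2S,3R,4S)-4-[(S)-[(tert-butyldimethylsilyl)oxy](4-hydroxy-3-methoxyphenyl)methyl]-2-(4-hydroxy-3-methoxyphenyl)tetrahydrofuran-3-carboxylate
Product: 17 methyl (2S,3S,4S)-4-[(S)-[(tert-butyldimethylsilyl)oxy](4-hydroxy-3-methoxyphenyl)methyl]-2-(4-hydroxy-3-methoxyphenyl)tetrahydrofuran-3-carboxylate (2,3-trans, 3,4-trans)
Conditions: NaOMe (4 equiv), MeOH, 40 °C; aq NH4Cl
Reagents that add atoms: none
Why: Base-mediated epimerisation through the ester enolate moves the C3 carboxylate from the crowded all-cis position to the position trans to both neighbours (3S), the thermodynamic all-trans ring, while the phenols ride as phenoxides and the secondary silyl ether withstands methoxide.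

Step 11
Reactants: 17 methyl (2S,3S,4S)-4-[(S)-[(tert-butyldimethylsilyl)oxy](4-hydroxy-3-methoxyphenyl)methyl]-2-(4-hydroxy-3-methoxyphenyl)tetrahydrofuran-3-carboxylate
Product: 18 4-[(2S,3R,4S)-4-[(S)-[(tert-butyldimethylsilyl)oxy](4-hydroxy-3-methoxyphenyl)methyl]-3-(hydroxymethyl)tetrahydrofuran-2-yl]-2-methoxyphenol
Conditions: LiAlH4 (4 equiv), THF, 0 °C → rt; aq KNaC4H4O6
Reagents that add atoms: none
Why: Hydride reduction of the methyl ester gives C9H2OH (the excess covers the two phenols) without affecting any stereocentre or the silyl ether.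

Step 12
Reactants: 18 4-[(2S,3R,4S)-4-[(S)-[(tert-butyldimethylsilyl)oxy](4-hydroxy-3-methoxyphenyl)methyl]-3-(hydroxymethyl)tetrahydrofuran-2-yl]-2-methoxyphenol
Product: 19 4-[(2S,3R,4S)-4-[(S)-hydroxy(4-hydroxy-3-methoxyphenyl)methyl]-3-(hydroxymethyl)tetrahydrofuran-2-yl]-2-methoxyphenol
Conditions: Bu4NF (3 equiv), AcOH (3 equiv), THF, rt
Reagents that add atoms: none
Why: Fluoride-mediated desilylation under buffered, non-acidic conditions frees the Ca hydroxyl without ionising the p-hydroxybenzylic carbinol, which under acid could close onto C9–OH.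

Compound list
1 | 4-(benzyloxy)-3-methoxybenzaldehyde | COc1cc(C=O)ccc1OCc1ccccc1 | starting material
2 | vinylmagnesium bromide | C=C[Mg]Br | starting material
3 | rac-1-[4-(benzyloxy)-3-methoxyphenyl]prop-2-en-1-ol | COc1cc(C(O)C=C)ccc1OCc1ccccc1 | intermediate
4 | trimethyl orthoacetate | CC(OC)(OC)OC | starting material
5 | 1-[4-(benzyloxy)-3-methoxyphenyl]allyl methyl ketene acetal | C=C(OC)OC(C=C)c1ccc(OCc2ccccc2)c(OC)c1 | intermediate (not isolated)
6 | methyl (E)-5-[4-(benzyloxy)-3-methoxyphenyl]pent-4-enoate | COC(=O)CC/C=C/c1ccc(OCc2ccccc2)c(OC)c1 | intermediate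
7 | methyl 3-[(2R,3R)-3-[4-(benzyloxy)-3-methoxyphenyl]oxiran-2-yl]propanoate | COc1cc([C@H]2O[C@@H]2CCC(=O)OC)ccc1OCc1ccccc1 | intermediate
8 | methyl (1R,2R)-2-[(S)-[4-(benzyloxy)-3-methoxyphenyl](hydroxy)methyl]cyclopropane-1-carboxylate | COc1cc([C@@H](O)[C@@H]2C[C@H]2C(=O)OC)ccc1OCc1ccccc1 | intermediate
9 | methyl (1R,2R)-2-[(S)-[4-(benzyloxy)-3-methoxyphenyl][(tert-butyldimethylsilyl)oxy]methyl]cyclopropane-1-carboxylate | COc1cc([C@@H](O[Si](C)(C)C(C)(C)C)[C@@H]2C[C@H]2C(=O)OC)ccc1OCc1ccccc1 | intermediate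
10 | 4-(benzyloxy)-3-methoxybenzoic acid | COc1cc(C(=O)O)ccc1OCc1ccccc1 | starting material
11 | 4-(benzyloxy)-3-methoxybenzoyl chloride | COc1cc(C(=O)Cl)ccc1OCc1ccccc1 | intermediate
12 | methyl (2R)-1-[4-(benzyloxy)-3-methoxybenzoyl]-2-[(S)-[4-(benzyloxy)-3-methoxyphenyl][(tert-butyldimethylsilyl)oxy]methyl]cyclopropane-1-carboxylate, either configuration at C1 | COc1cc([C@@H](O[Si](C)(C)C(C)(C)C)[C@@H]2CC2(C(=O)OC)C(=O)c2ccc(OCc3ccccc3)c(OC)c2)ccc1OCc1ccccc1 | intermediate
13 | iodomagnesium enolate of methyl (3R,4S)-2-[4-(benzyloxy)-3-methoxybenzoyl]-4-[4-(benzyloxy)-3-methoxyphenyl]-4-[(tert-butyldimethylsilyl)oxy]-3-(iodomethyl)butanoate | COC(=O)C(=C(O[Mg]I)c1ccc(OCc2ccccc2)c(OC)c1)[C@@H](CI)[C@H](O[Si](C)(C)C(C)(C)C)c1ccc(OCc2ccccc2)c(OC)c1 | intermediate (not isolated)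
14 | methyl (4S)-2-[4-(benzyloxy)-3-methoxyphenyl]-4-[(S)-[4-(benzyloxy)-3-methoxyphenyl][(tert-butyldimethylsilyl)oxy]methyl]-4,5-dihydrofuran-3-carboxylate | COc1cc([C@@H](O[Si](C)(C)C(C)(C)C)[C@@H]2COC(c3ccc(OCc4ccccc4)c(OC)c3)=C2C(=O)OC)ccc1OCc1ccccc1 | intermediate
15 | methyl (4S)-4-[(S)-[(tert-butyldimethylsilyl)oxy](4-hydroxy-3-methoxyphenyl)methyl]-2-(4-hydroxy-3-methoxyphenyl)-4,5-dihydrofuran-3-carboxylate | COc1cc([C@@H](O[Si](C)(C)C(C)(C)C)[C@@H]2COC(c3ccc(O)c(OC)c3)=C2C(=O)OC)ccc1O | intermediate (not isolated)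
16 | methyl (2S,3R,4S)-4-[(S)-[(tert-butyldimethylsilyl)oxy](4-hydroxy-3-methoxyphenyl)methyl]-2-(4-hydroxy-3-methoxyphenyl)tetrahydrofuran-3-carboxylate (all-cis) | COc1cc([C@@H](O[Si](C)(C)C(C)(C)C)[C@@H]2CO[C@H](c3ccc(O)c(OC)c3)[C@@H]2C(=O)OC)ccc1O | intermediate
17 | methyl (2S,3S,4S)-4-[(S)-[(tert-butyldimethylsilyl)oxy](4-hydroxy-3-methoxyphenyl)methyl]-2-(4-hydroxy-3-methoxyphenyl)tetrahydrofuran-3-carboxylate (all-trans) | COc1cc([C@@H](O[Si](C)(C)C(C)(C)C)[C@@H]2CO[C@H](c3ccc(O)c(OC)c3)[C@H]2C(=O)OC)ccc1O | intermediate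
18 | 4-[(2S,3R,4S)-4-[(S)-[(tert-butyldimethylsilyl)oxy](4-hydroxy-3-methoxyphenyl)methyl]-3-(hydroxymethyl)tetrahydrofuran-2-yl]-2-methoxyphenol | COc1cc([C@@H](O[Si](C)(C)C(C)(C)C)[C@@H]2CO[C@H](c3ccc(O)c(OC)c3)[C@H]2CO)ccc1O | intermediate
19 | 4-[(2S,3R,4S)-4-[(S)-hydroxy(4-hydroxy-3-methoxyphenyl)methyl]-3-(hydroxymethyl)tetrahydrofuran-2-yl]-2-methoxyphenol | COc1cc([C@@H](O)[C@@H]2CO[C@H](c3ccc(O)c(OC)c3)[C@H]2CO)ccc1O | target

Total step count: 12. Longest linear sequence: 11 steps (1 to 19 through steps 1–5 and 7–12; step 6 is a one-step side branch).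

Steps most likely to fail

Step 8. The chelated iodo enolate may mainly reclose at carbon, so that the catalyst only interconverts the C3 epimers of 12. Prolonged heating with the Lewis acid may also ionise the benzylic silyl ether or let iodide demethylate the chelated ester. The fallback separates opening from closure and sets out from 12. A full equivalent of MgI2 in Et2O–CH2Cl2 at 0 °C, quenched cold at pH 7, should give methyl (3R,4S)-2-[4-(benzyloxy)-3-methoxybenzoyl]-4-[4-(benzyloxy)-3-methoxyphenyl]-4-[(tert-butyldimethylsilyl)oxy]-3-(iodomethyl)butanoate F1 (Lewis acid–halide opening of an acyl cyclopropane to a γ-iodo carbonyl compound). Ag2CO3 in MeCN at room temperature then abstracts iodide and drives the 5-exo-tet O-alkylation of the keto ester, and the route is rejoined at 14.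

Step 9. The tetrasubstituted push–pull alkene may be reduced so slowly on palladium that forcing conditions begin to hydrogenolyse the benzylic C2–O1 or Ca–O bonds, or hydrogen may add with poor facial selectivity. The fallback uncouples alkene reduction from debenzylation and sets out from 14. Conjugate reduction with nickel boride (NaBH4, NiCl2·6H2O, MeOH–THF, 0 °C), which leaves benzyl ethers intact, should give methyl (2S,4S)-2-[4-(benzyloxy)-3-methoxyphenyl]-4-[(S)-[4-(benzyloxy)-3-methoxyphenyl][(tert-butyldimethylsilyl)oxy]methyl]tetrahydrofuran-3-carboxylate F2 as a mixture at C3. NaOMe in MeOH equilibrates it to the all-trans (2S,3S,4S) dibenzyl ester F3. Brief hydrogenolysis of the two aryl benzyl ethers alone (H2, 1 atm, Pd/C, EtOAc) returns to the route at 17.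

Step 4. Ring closure may run partly or mainly through a cation-bridged transition state that places the ester cis to the carbinol arm, after which the alkoxide lactonises and the material leaves the route. The fallback accepts that path and sets out from 7.
- Closure under lithium conditions (LiN(i-Pr)2, THF, no additive) is taken to (1S,4S,5R)-4-[4-(benzyloxy)-3-methoxyphenyl]-3-oxabicyclo[3.1.0]hexan-2-one F4.
- LiOH in aqueous THF opens it to lithium (1S,2R)-2-[(S)-[4-(benzyloxy)-3-methoxyphenyl](hydroxy)methyl]cyclopropane-1-carboxylate F5.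
- Silylation at both oxygens (TBSCl, imidazole, DMF) gives tert-butyldimethylsilyl (1S,2R)-2-[(S)-[4-(benzyloxy)-3-methoxyphenyl][(tert-butyldimethylsilyl)oxy]methyl]cyclopropane-1-carboxylate F6.
- K2CO3 in aqueous MeOH cleaves only the silyl ester to (1S,2R)-2-[(S)-[4-(benzyloxy)-3-methoxyphenyl][(tert-butyldimethylsilyl)oxy]methyl]cyclopropane-1-carboxylic acid F7.
- MeI/K2CO3 in DMF gives methyl (1S,2R)-2-[(S)-[4-(benzyloxy)-3-methoxyphenyl][(tert-butyldimethylsilyl)oxy]methyl]cyclopropane-1-carboxylate F8, the C3 epimer of 9.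
- Acylation of this ester under the conditions of step 7 returns to the route at 12, since C3 loses its configuration in the enolate.

Further compounds
F1 | step 8 | methyl (3R,4S)-2-[4-(benzyloxy)-3-methoxybenzoyl]-4-[4-(benzyloxy)-3-methoxyphenyl]-4-[(tert-butyldimethylsilyl)oxy]-3-(iodomethyl)butanoate (C2 epimers) | COC(=O)C(C(=O)c1ccc(OCc2ccccc2)c(OC)c1)[C@@H](CI)[C@H](O[Si](C)(C)C(C)(C)C)c1ccc(OCc2ccccc2)c(OC)c1
F2 | step 9 | methyl (2S,4S)-2-[4-(benzyloxy)-3-methoxyphenyl]-4-[(S)-[4-(benzyloxy)-3-methoxyphenyl][(tert-butyldimethylsilyl)oxy]methyl]tetrahydrofuran-3-carboxylate (C3 epimers) | COc1cc([C@@H](O[Si](C)(C)C(C)(C)C)[C@@H]2CO[C@H](c3ccc(OCc4ccccc4)c(OC)c3)C2C(=O)OC)ccc1OCc1ccccc1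
F3 | step 9 | methyl (2S,3S,4S)-2-[4-(benzyloxy)-3-methoxyphenyl]-4-[(S)-[4-(benzyloxy)-3-methoxyphenyl][(tert-butyldimethylsilyl)oxy]methyl]tetrahydrofuran-3-carboxylate (all-trans) | COc1cc([C@@H](O[Si](C)(C)C(C)(C)C)[C@@H]2CO[C@H](c3ccc(OCc4ccccc4)c(OC)c3)[C@H]2C(=O)OC)ccc1OCc1ccccc1
F4 | step 4 | (1S,4S,5R)-4-[4-(benzyloxy)-3-methoxyphenyl]-3-oxabicyclo[3.1.0]hexan-2-one | COc1cc([C@H]2OC(=O)[C@H]3C[C@@H]23)ccc1OCc1ccccc1
F5 | step 4 | lithium (1S,2R)-2-[(S)-[4-(benzyloxy)-3-methoxyphenyl](hydroxy)methyl]cyclopropane-1-carboxylate | [Li+].COc1cc([C@@H](O)[C@@H]2C[C@@H]2C(=O)[O-])ccc1OCc1ccccc1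
F6 | step 4 | tert-butyldimethylsilyl (1S,2R)-2-[(S)-[4-(benzyloxy)-3-methoxyphenyl][(tert-butyldimethylsilyl)oxy]methyl]cyclopropane-1-carboxylate | COc1cc([C@@H](O[Si](C)(C)C(C)(C)C)[C@@H]2C[C@@H]2C(=O)O[Si](C)(C)C(C)(C)C)ccc1OCc1ccccc1
F7 | step 4 | (1S,2R)-2-[(S)-[4-(benzyloxy)-3-methoxyphenyl][(tert-butyldimethylsilyl)oxy]methyl]cyclopropane-1-carboxylic acid | COc1cc([C@@H](O[Si](C)(C)C(C)(C)C)[C@@H]2C[C@@H]2C(=O)O)ccc1OCc1ccccc1
F8 | step 4 | methyl (1S,2R)-2-[(S)-[4-(benzyloxy)-3-methoxyphenyl][(tert-butyldimethylsilyl)oxy]methyl]cyclopropane-1-carboxylate | COc1cc([C@@H](O[Si](C)(C)C(C)(C)C)[C@@H]2C[C@@H]2C(=O)OC)ccc1OCc1ccccc1
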